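## Structural features

The target is a 1,5-dioxaspiro[2.4]heptane: a tetrahydrofuran (O1, C2, C3, C4, C5) that shares C3 with a terminal oxirane (C6–O7). C2 carries the 4-hydroxy-3-methoxyphenyl ring (ring B) directly, and C4 carries the 3-hydroxy-4-methoxyphenyl ring (ring A) through the C7' methylene. The stereocentres C2, C3 and C4 are contiguous and all S. Ring B, the oxirane CH2 (C6) and the C7' group lie on one face of the tetrahydrofuran, and O7 lies on the other. The fragile points are the spiro-oxirane (acid, nucleophiles), the benzylic ether C2–O1 (it can ionise towards a quinone methide once the para-phenol of ring B is free) and the two phenols. The real difficulty is the fully substituted C3, which bears two C–O bonds and must be set relative to both neighbours, together with C2, whose configuration is easily lost through a benzylic cation. The key step uses the fact that O1 on C2 and O7 on C3 are the two oxygens of an anti-opened C2–C3 oxirane. If O7 is first placed as an epoxide across a C2=C3 alkene in which ring B is cis to C6, attack of the C5 hydroxyl at benzylic C2 with inversion sets the C2/C3 relationship, keeps O7 on C3 and leaves the C6 hydroxyl free for the later spiro-oxirane.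

## Logic of the disconnections

**23 to 21 (through 22).** The O7–C6 bond of the oxirane and the two phenolic O–acyl bonds are cut. The oxirane is the most sensitive function, so it is made last by displacement of a primary sulfonate by the tertiary C3 alkoxide. The C3–O7 bond is never broken, so C3 keeps its configuration. The gain is that every earlier intermediate is a robust aryl ester and one basic operation finishes the molecule. The forward step must close the oxirane faster than methoxide can open it and must not ionise C2–O1 once the para-phenol of ring B is free.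

**21 to 20.** The O–S bond at C6 is cut. This reduces the problem to a 1,2-diol with one primary and one tertiary hydroxyl. The forward step only has to sulfonylate the primary hydroxyl selectively.

**20 to 19.** The O1–C2 bond is cut; this is the key disconnection. The ring and the C2 stereocentre are traced back to an acyclic epoxy diol whose two hydroxyls are 1,4-related along C6–C3–C4–C5. Its stereochemistry is written entirely by alkene geometry and by an asymmetric epoxidation. The forward step must open the oxirane at C2 and not at C3, must use the C5 and not the C6 hydroxyl, and must proceed with inversion. This requires ring B to be an electron-poor aryl ester and to sit cis to C6 on the oxirane.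

**19 to 18 to 17.** The O–Si bond at C5 is cut, then the two oxirane C–O bonds. The titanium-mediated epoxidation should see exactly one free hydroxyl, the allylic one. A free C5 hydroxyl would bind titanium as a chelating 1,4-diol and could open the oxirane on the metal before it is isolated. The C5 oxygen therefore stays silylated through the epoxidation and is released only just before the acid step. The forward epoxidation must choose one alkene face on a Z-configured, C2-branched allylic alcohol. C4 carries two CH2 groups of similar size, so its own facial bias should be small and the tartrate should dominate.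

**17 to 15 and 16.** The C3–C6 bond is cut. A palladium-catalysed hydroxymethyl transfer keeps the alkene geometry, so the geometry problem moves to the enol triflate. The forward step requires transfer of an sp3 carbon from tin to a crowded alkenyl triflate.

**15 to 13 (through 14).** The enol O–S bond is cut, and the C2=C3 geometry is traced to an enolate. The benzylic CH2 of the ketone is far more acidic than C4–H, so deprotonation is regioselective and leaves C4 alone. The conjugated enolate should place ring B cis to oxygen and trans to the branched C4 substituent, which is the geometry needed later (ring B cis to C6). The forward step needs this enolate geometry and needs aryl protecting groups without α-protons, which the pivalates provide. A trans-hydrometalation of an aryl alkyne could give the same geometry. It was not chosen because it needs the C5 hydroxyl free as a directing group, then protected again, and because its regiochemistry on an aryl alkyne is harder to predict.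

**13 to 8 and 11 (through 12).** The C2–C3 bond is cut between the carbonyl carbon and the benzylic CH2. A thioester–organozinc coupling is neutral, stops at the ketone, tolerates aryl esters and does not epimerise C4. The forward step requires a clean zinc insertion into a benzylic bromide that carries an ester.

**8 to 7 to 6 to 4 (through 5).** The C–S bond, the O–Si bond and then the C4–C5 bond are cut. C4 is set by hydroxymethylation of a titanium enolate on a chiral oxazolidinone; the (R)-auxiliary gives the S centre. Silylation keeps the two oxygenated arms at C4 distinct and masks the future O1. Thiolysis removes the auxiliary and provides the acyl donor for the ketone. The enolate step needs full facial control and an aryl ester that tolerates TiCl4.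

**4 to 1 and 2 (through 3); 11 to 10 to 9.** The N–acyl and O–acyl bonds are cut, and on the other branch the benzylic C–Br and phenolic O–acyl bonds. These lead to three commercial materials. The only requirement is that the phenol of 1 is acylated before it can attack the activated acid.

## Other disconnections considered

**Alternative 1:** The cut removes O1–C2, C3–C4 and the ring A–C7' bond in one operation. It leads from the 4-arylidene tetrahydrofuran-3,3-diester A1 to three small components: the arylidene malonate A2, prop-2-yn-1-ol A3 and the aryl iodide A4.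
- Forward step: the alkoxide of A3 would add to A2 (O1–C2). The malonate anion would attack the alkyne anti to an ArPdI species formed from A4 and zerovalent palladium (C3–C4, 5-exo-dig). Reductive elimination would attach ring A to C7' with defined alkene geometry.
- In its favour: three bonds, the ring and the whole carbon skeleton come from trivial building blocks. The silyl ethers on the phenols would come off with fluoride at the end, which is milder than a carbonate methanolysis.
- Against it here: C2 arises from an uncontrolled conjugate addition, so A1 would be racemic without a resolution or a chiral catalyst. C3 arrives with two ester carbons that must be degraded to one oxygen and one CH2O (dealkoxycarbonylation, enolate oxidation, reduction) before the spiro-oxirane can be made. C4 must still be set by face-selective hydrogenation of C4=C7'.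
- Comparison: this alternative is better in bonds formed per step and equal in the sulfonate/base oxirane closure it would eventually need. It is weaker in stereocontrol: none of the three centres is fixed in its key step, whereas the chosen route sets C4 by an auxiliary, C3 by the tartrate and C2 by a stereospecific inversion. The repair at C3 would cost about as many steps as the convergence saves.

**Alternative 2:** The cut is the C3–C4 bond (with the C7'–H bond), from the 3-methylene tetrahydrofuran A5 back to the enyne A6, a ring B propargylic ether of a ring A cinnamyl alcohol.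
- Forward step: H–Pd–OAc (from Pd(OAc)2 or Pd2(dba)3 and acetic acid) would add to the terminal alkyne with palladium on C3. The alkenylpalladium would insert the cinnamyl alkene in the 5-exo mode to form C3–C4. A silane would reduce the benzylic C7'–Pd bond.
- In its favour: A6 needs only one catalytically set stereocentre (C2, by asymmetric alkynylation) and one etherification. The exocyclic methylene of A5 is one epoxidation away from the spiro-oxirane, and attack from the face opposite the two cis substituents would give the correct O7 orientation. No diol, sulfonate or base step is needed.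
- Against it here: C4 is fixed only by 1,3-relay from C2 in the cyclisation, and the 2,4-cis preference is not assured. C2 is both benzylic and propargylic and carries an electron-rich para-silyloxyaryl group, so ionisation and racemisation under the mildly acidic palladium conditions are a concern. The late epoxidation gives the right face only if the 2,4-cis arrangement has been achieved.
- Comparison: this alternative is clearly better in step economy (roughly half the operations) and equal in the mildness of its endgame. It is weaker in the independence of its stereocontrol, because the chosen route sets each centre by a separate event. Its weak point, a labile C2–O bond, is the same kind of risk that the chosen key step carries. If the cyclisation proved highly cis-selective, this would be the more efficient synthesis.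

**Alternative 3:** The cut is the C4–C5 bond, from the tertiary alcohol A7 back to the O1-linked acetic acid A8, in which C2 and C3 are already in place and C4 is the inner carbon of a styrene.
- Forward step: photoredox oxidation of the carboxylate (for example with Ir[dF(CF3)ppy]2(dtbbpy)PF6 and a base under visible light) and loss of CO2 would give the α-alkoxymethyl radical at C5. It would add 5-exo-trig to C4, and the benzylic radical at C7' would be reduced and protonated.
- In its favour: the conditions are neutral and mild. C2 and C3 are never exposed to cationic chemistry, because C2–O1 is made by ordinary etherification with retention. A7 has the same C3 tertiary alcohol and primary oxygen as 20, so the endgame would be the same.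
- Against it here: the new C4 centre is governed only by the conformational preference of the radical transition state next to the quaternary C3, so a mixture of C4 epimers is likely. A8 needs its own stereocontrolled synthesis of an anti-configured benzylic ether and tertiary allylic alcohol, and the alkylation of a hindered secondary hydroxyl beside a free tertiary one. Three different silyl ethers must later be distinguished.
- Comparison: this alternative is better in protecting C2 from ionisation and equal in its endgame and overall length. It is weaker in the control of C4, which the chosen route fixes at the start with an auxiliary, and in the accessibility of its cyclisation substrate.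

Key step: step 12

Remark on the chemistry: ring positions are O1, C2, C3, C4, C5 (tetrahydrofuran), C6–O7 (oxirane) and C7' (benzylic CH2); pivaloyl is 2,2-dimethylpropanoyl; the enolate of 13 is assumed to prefer the geometry with ring B cis to oxygen, as expected for a benzylic ketone enolate with a branched group on the carbonyl carbon.

## Route

Step 1
Reactants: 1 3-(3-hydroxy-4-methoxyphenyl)propanoic acid; 2 (4R)-4-benzyl-1,3-oxazolidin-2-one
Product: 4 (4R)-4-benzyl-3-{3-[4-methoxy-3-(pivaloyloxy)phenyl]propanoyl}-1,3-oxazolidin-2-one, via mixed pivalic anhydride 3 (not isolated)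
Conditions: PivCl (2.4 equiv), Et3N, DMAP (cat.), THF, −20 °C (1 added slowly); then 2, LiCl, rt
Reagents that add atoms: pivaloyl chloride, CC(C)(C)C(Cl)=O
Why: With the acid added slowly to excess pivaloyl chloride, the phenol should be pivaloylated and the carboxylate converted into anhydride 3 before either can attack the anhydride; LiCl-assisted N-acylation of 2 then occurs at the unhindered carbonyl of 3 (mixed-anhydride acylation of an Evans auxiliary).

Step 2
Reactants: 4 (4R)-4-benzyl-3-{3-[4-methoxy-3-(pivaloyloxy)phenyl]propanoyl}-1,3-oxazolidin-2-one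
Product: 6 (4R)-4-benzyl-3-{(2S)-2-(hydroxymethyl)-3-[4-methoxy-3-(pivaloyloxy)phenyl]propanoyl}-1,3-oxazolidin-2-one, via trichlorotitanium Z-enolate 5 (not isolated)
Conditions: TiCl4, iPr2NEt, CH2Cl2, 0 °C; then 1,3,5-trioxane, TiCl4, 0 °C
Reagents that add atoms: 1,3,5-trioxane (formaldehyde source), C1OCOCO1
Why: Soft enolisation gives the chelated Z-enolate 5, which should be attacked by the TiCl4-activated formaldehyde equivalent on the face away from the benzyl group of the auxiliary (Evans-type titanium enolate hydroxymethylation); with the (R)-auxiliary this sets the future C4 as S, and the aryl pivalate should be inert to TiCl4 at 0 °C.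

Step 3
Reactants: 6 (4R)-4-benzyl-3-{(2S)-2-(hydroxymethyl)-3-[4-methoxy-3-(pivaloyloxy)phenyl]propanoyl}-1,3-oxazolidin-2-one
Product: 7 (4R)-4-benzyl-3-{(2S)-2-[(tert-butyldimethylsilyloxy)methyl]-3-[4-methoxy-3-(pivaloyloxy)phenyl]propanoyl}-1,3-oxazolidin-2-one
Conditions: TBSCl, imidazole, DMF, rt
Reagents that add atoms: tert-butyldimethylsilyl chloride, CC(C)(C)[Si](C)(C)Cl
Why: Standard silylation of a primary alcohol; it masks the future O1 through the organometallic, basic and titanium-mediated steps and prevents retro-aldol or acyl-migration chemistry of the β-hydroxy carbonyl unit.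

Step 4
Reactants: 7 (4R)-4-benzyl-3-{(2S)-2-[(tert-butyldimethylsilyloxy)methyl]-3-[4-methoxy-3-(pivaloyloxy)phenyl]propanoyl}-1,3-oxazolidin-2-one
Product: 8 S-ethyl (2S)-2-[(tert-butyldimethylsilyloxy)methyl]-3-[4-methoxy-3-(pivaloyloxy)phenyl]propanethioate
Conditions: EtSH, n-BuLi, THF, −20 → 0 °C
Reagents that add atoms: ethanethiol, CCS
Why: Lithium ethanethiolate should cleave the activated exocyclic imide carbonyl within minutes at low temperature (thiolysis of an N-acyl oxazolidinone) and release 2 for re-use; the hindered aryl pivalate and the C4 centre should be untouched under these conditions.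

Step 5
Reactants: 9 2-methoxy-4-methylphenol
Product: 10 2-methoxy-4-methylphenyl pivalate
Conditions: PivCl, Et3N, DMAP (cat.), CH2Cl2, 0 °C → rt
Reagents that add atoms: pivaloyl chloride, CC(C)(C)C(Cl)=O
Why: Routine O-acylation of a phenol; the pivalate has no α-protons (needed in step 8) and makes ring B electron-poor enough for the key step.

Step 6
Reactants: 10 2-methoxy-4-methylphenyl pivalate
Product: 11 4-(bromomethyl)-2-methoxyphenyl pivalate
Conditions: NBS, AIBN (cat.), PhCF3, 80 °C
Reagents that add atoms: N-bromosuccinimide, O=C1CCC(=O)N1Br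
Why: Wohl–Ziegler benzylic bromination; the acyloxy group deactivates the ring towards electrophilic bromination, so the radical pathway at the methyl group should dominate.

Step 7
Reactants: 8 S-ethyl (2S)-2-[(tert-butyldimethylsilyloxy)methyl]-3-[4-methoxy-3-(pivaloyloxy)phenyl]propanethioate; 11 4-(bromomethyl)-2-methoxyphenyl pivalate
Product: 13 (3S)-3-[(tert-butyldimethylsilyloxy)methyl]-1-[3-methoxy-4-(pivaloyloxy)phenyl]-4-[4-methoxy-3-(pivaloyloxy)phenyl]butan-2-one, via benzylzinc bromide 12 (not isolated)
Conditions: 11, Zn dust, THF, 0 °C; then 8, PdCl2(PPh3)2 (5 mol %), toluene, rt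
Reagents that add atoms: none
Why: Zinc should insert into the benzylic C–Br bond without touching the ester, and the Fukuyama coupling (thioester plus organozinc under zerovalent palladium catalysis) stops at the ketone under neutral conditions, so the C4 centre α to the carbonyl should not epimerise.

Step 8
Reactants: 13 (3S)-3-[(tert-butyldimethylsilyloxy)methyl]-1-[3-methoxy-4-(pivaloyloxy)phenyl]-4-[4-methoxy-3-(pivaloyloxy)phenyl]butan-2-one
Product: 15 (1Z,3S)-3-[(tert-butyldimethylsilyloxy)methyl]-1-[3-methoxy-4-(pivaloyloxy)phenyl]-4-[4-methoxy-3-(pivaloyloxy)phenyl]but-1-en-2-yl trifluoromethanesulfonate, via potassium Z-enolate 14 (not isolated)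
Conditions: KN(SiMe3)2 (1.1 equiv), THF, −78 °C; then PhNTf2, −78 → 0 °C
Reagents that add atoms: N-phenylbis(trifluoromethanesulfonimide), O=S(=O)(N(c1ccccc1)S(=O)(=O)C(F)(F)F)C(F)(F)F
Why: The doubly activated benzylic CH2 should be deprotonated far faster than the hindered C4–H, and the conjugated enolate 14 should place ring B cis to oxygen and trans to the branched C4 substituent; O-triflation traps this geometry (regio- and stereoselective enol triflate formation), and the pivalates and C4 should be unaffected.

Step 9
Reactants: 15 (1Z,3S)-3-[(tert-butyldimethylsilyloxy)methyl]-1-[3-methoxy-4-(pivaloyloxy)phenyl]-4-[4-methoxy-3-(pivaloyloxy)phenyl]but-1-en-2-yl trifluoromethanesulfonate; 16 (tributylstannyl)methanol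
Product: 17 (2Z)-2-{(2R)-1-(tert-butyldimethylsilyloxy)-3-[4-methoxy-3-(pivaloyloxy)phenyl]propan-2-yl}-3-[3-methoxy-4-(pivaloyloxy)phenyl]prop-2-en-1-ol
Conditions: Pd(PPh3)4 (10 mol %), LiCl, 1,4-dioxane, 90 °C
Reagents that add atoms: none
Why: Stille–Kosugi hydroxymethylation: oxidative addition of the alkenyl triflate, transfer of CH2OH from tin and reductive elimination all proceed with retention, so the CH2OH group should end cis to ring B; the descriptor at C4 changes to R only because the priorities change.

Step 10
Reactants: 17 (2Z)-2-{(2R)-1-(tert-butyldimethylsilyloxy)-3-[4-methoxy-3-(pivaloyloxy)phenyl]propan-2-yl}-3-[3-methoxy-4-(pivaloyloxy)phenyl]prop-2-en-1-ol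
Product: 18 {(2S,3R)-2-{(2S)-1-(tert-butyldimethylsilyloxy)-3-[4-methoxy-3-(pivaloyloxy)phenyl]propan-2-yl}-3-[3-methoxy-4-(pivaloyloxy)phenyl]oxiran-2-yl}methanol
Conditions: Ti(OiPr)4 (1.0 equiv), L-(+)-diethyl tartrate (1.2 equiv), t-BuOOH (decane), 4 Å molecular sieves, CH2Cl2, −20 °C; aqueous tartaric acid work-up
Reagents that add atoms: tert-butyl hydroperoxide, CC(C)(C)OO
Why: Sharpless asymmetric epoxidation of the single free allylic alcohol; L-(+)-tartrate should deliver oxygen to the face that gives the (2S,3R)-oxirane, the sense known for cis-3-aryl allylic alcohols, and the cis relationship of ring B and CH2OH is carried over stereospecifically. A full equivalent of the Ti(OiPr)4–tartrate reagent is used because Z-substituted, C2-branched substrates react slowly; the silyl ether keeps the C5 oxygen off titanium, and diastereomers would be removed by chromatography.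

Step 11
Reactants: 18 {(2S,3R)-2-{(2S)-1-(tert-butyldimethylsilyloxy)-3-[4-methoxy-3-(pivaloyloxy)phenyl]propan-2-yl}-3-[3-methoxy-4-(pivaloyloxy)phenyl]oxiran-2-yl}methanol
Product: 19 {(2S,3R)-2-{(2S)-1-hydroxy-3-[4-methoxy-3-(pivaloyloxy)phenyl]propan-2-yl}-3-[3-methoxy-4-(pivaloyloxy)phenyl]oxiran-2-yl}methanol
Conditions: Bu4NF, AcOH (1:1), THF, 0 °C → rt
Reagents that add atoms: none
Why: Acetic acid-buffered fluoride should remove the primary silyl ether near neutrality, so neither Payne rearrangement of the epoxy alcohol nor cleavage of the aryl pivalates is expected; the C5 hydroxyl is released only when the acid step is due.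

Step 12
Reactants: 19 {(2S,3R)-2-{(2S)-1-hydroxy-3-[4-methoxy-3-(pivaloyloxy)phenyl]propan-2-yl}-3-[3-methoxy-4-(pivaloyloxy)phenyl]oxiran-2-yl}methanol
Product: 20 (2S,3S,4S)-3-(hydroxymethyl)-2-[3-methoxy-4-(pivaloyloxy)phenyl]-4-[4-methoxy-3-(pivaloyloxy)benzyl]oxolan-3-ol
Conditions: (+)-camphor-10-sulfonic acid (10 mol %), CH2Cl2, 0 °C → rt
Reagents that add atoms: none
Why: The sulfonic acid protonates or hydrogen-bonds O7 and weakens the benzylic C2–O7 bond; the C5 hydroxyl then attacks C2 from the side opposite O7 and a proton is lost, so O1–C2 forms while O7 stays on C3 as the tertiary alcohol. The closest known reaction type is the acid-catalysed endo-selective cyclisation of 3,4-epoxy alcohols that carry a π-activating group on the distal oxirane carbon. The tetrahydrofuran closes in the 5-endo mode (both oxirane carbons end up in the ring); attack at C3 would be 4-exo and would meet a fully substituted, non-benzylic carbon. The only new stereocentre is C2, set by stereospecific inversion of the (3R)-oxirane carbon, whose configuration came from the alkene geometry of step 8 and the tartrate of step 10; C3 keeps its C–O7 bond and C4 is not involved. The step needs attack at C2 and not C3, by the C5 and not the C6 hydroxyl, and in an SN2-like course. Benzylic activation and ring size should give the first, and the C6 hydroxyl could only close a strained oxetane. The para-pivaloyloxy group on ring B is a much weaker donor than a free or alkylated phenol and should keep charge development at C2 small enough for inversion; the aprotic solvent and catalytic acid leave no external nucleophile to compete.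

Step 13
Reactants: 20 (2S,3S,4S)-3-(hydroxymethyl)-2-[3-methoxy-4-(pivaloyloxy)phenyl]-4-[4-methoxy-3-(pivaloyloxy)benzyl]oxolan-3-ol
Product: 21 {(2S,3S,4S)-3-hydroxy-2-[3-methoxy-4-(pivaloyloxy)phenyl]-4-[4-methoxy-3-(pivaloyloxy)benzyl]oxolan-3-yl}methyl 4-methylbenzenesulfonate
Conditions: TsCl, Et3N, Bu2SnO (5 mol %), CH2Cl2, rt
Reagents that add atoms: 4-methylbenzenesulfonyl chloride, Cc1ccc(cc1)S(=O)(=O)Cl
Why: Tin-acetal-catalysed monosulfonylation of a 1,2-diol: the stannylene activates the primary oxygen and the tertiary C3 hydroxyl is too hindered to react, so only the C6 hydroxyl should be tosylated.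

Step 14
Reactants: 21 {(2S,3S,4S)-3-hydroxy-2-[3-methoxy-4-(pivaloyloxy)phenyl]-4-[4-methoxy-3-(pivaloyloxy)benzyl]oxolan-3-yl}methyl 4-methylbenzenesulfonate
Product: 23 5-{[(3S,4S,7S)-4-(4-hydroxy-3-methoxyphenyl)-1,5-dioxaspiro[2.4]heptan-7-yl]methyl}-2-methoxyphenol, via spiro-oxirane bis-pivalate 22 (not isolated)
Conditions: K2CO3, MeOH, 0 °C → rt; pH 7 buffer work-up
Reagents that add atoms: none
Why: The tertiary C3 alkoxide should displace the neighbouring primary tosylate (3-exo-tet Williamson closure) without touching the C3–O7 bond, so C3 keeps its configuration in 22; the same medium then removes both aryl pivalates by transesterification, and the buffered work-up returns the neutral phenols.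

## Compound list

1 | 3-(3-hydroxy-4-methoxyphenyl)propanoic acid | COc1ccc(CCC(=O)O)cc1O | starting material
2 | (4R)-4-benzyl-1,3-oxazolidin-2-one | O=C1OC[C@@H](Cc2ccccc2)N1 | starting material
3 | 3-[4-methoxy-3-(pivaloyloxy)phenyl]propanoic pivalic anhydride (formed in the flask) | COc1ccc(CCC(=O)OC(=O)C(C)(C)C)cc1OC(=O)C(C)(C)C | intermediate
4 | (4R)-4-benzyl-3-{3-[4-methoxy-3-(pivaloyloxy)phenyl]propanoyl}-1,3-oxazolidin-2-one | COc1ccc(CCC(=O)N2[C@H](Cc3ccccc3)COC2=O)cc1OC(=O)C(C)(C)C | intermediate
5 | trichlorotitanium (Z)-enolate of 4, O–TiCl3 cis to the arylmethyl group (formed in the flask) | COc1ccc(C/C=C(\O[Ti](Cl)(Cl)Cl)N2[C@H](Cc3ccccc3)COC2=O)cc1OC(=O)C(C)(C)C | intermediate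
6 | (4R)-4-benzyl-3-{(2S)-2-(hydroxymethyl)-3-[4-methoxy-3-(pivaloyloxy)phenyl]propanoyl}-1,3-oxazolidin-2-one | COc1ccc(C[C@@H](CO)C(=O)N2[C@H](Cc3ccccc3)COC2=O)cc1OC(=O)C(C)(C)C | intermediate
7 | (4R)-4-benzyl-3-{(2S)-2-[(tert-butyldimethylsilyloxy)methyl]-3-[4-methoxy-3-(pivaloyloxy)phenyl]propanoyl}-1,3-oxazolidin-2-one | COc1ccc(C[C@@H](CO[Si](C)(C)C(C)(C)C)C(=O)N2[C@H](Cc3ccccc3)COC2=O)cc1OC(=O)C(C)(C)C | intermediate
8 | S-ethyl (2S)-2-[(tert-butyldimethylsilyloxy)methyl]-3-[4-methoxy-3-(pivaloyloxy)phenyl]propanethioate | COc1ccc(C[C@@H](CO[Si](C)(C)C(C)(C)C)C(=O)SCC)cc1OC(=O)C(C)(C)C | intermediate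
9 | 2-methoxy-4-methylphenol | COc1cc(C)ccc1O | starting material
10 | 2-methoxy-4-methylphenyl pivalate | COc1cc(C)ccc1OC(=O)C(C)(C)C | intermediate
11 | 4-(bromomethyl)-2-methoxyphenyl pivalate | COc1cc(CBr)ccc1OC(=O)C(C)(C)C | intermediate
12 | [3-methoxy-4-(pivaloyloxy)benzyl]zinc bromide (formed in the flask) | COc1cc(C[Zn]Br)ccc1OC(=O)C(C)(C)C | intermediate
13 | (3S)-3-[(tert-butyldimethylsilyloxy)methyl]-1-[3-methoxy-4-(pivaloyloxy)phenyl]-4-[4-methoxy-3-(pivaloyloxy)phenyl]butan-2-one | COc1ccc(C[C@@H](CO[Si](C)(C)C(C)(C)C)C(=O)Cc2ccc(OC(=O)C(C)(C)C)c(OC)c2)cc1OC(=O)C(C)(C)C | intermediate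
14 | potassium (Z)-enolate of 13, oxygen cis to ring B (formed in the flask) | COc1ccc(C[C@@H](CO[Si](C)(C)C(C)(C)C)/C([O-])=C/c2ccc(OC(=O)C(C)(C)C)c(OC)c2)cc1OC(=O)C(C)(C)C.[K+] | intermediate
15 | (1Z,3S)-3-[(tert-butyldimethylsilyloxy)methyl]-1-[3-methoxy-4-(pivaloyloxy)phenyl]-4-[4-methoxy-3-(pivaloyloxy)phenyl]but-1-en-2-yl trifluoromethanesulfonate | COc1ccc(C[C@@H](CO[Si](C)(C)C(C)(C)C)/C(OS(=O)(=O)C(F)(F)F)=C/c2ccc(OC(=O)C(C)(C)C)c(OC)c2)cc1OC(=O)C(C)(C)C | intermediate
16 | (tributylstannyl)methanol | OC[Sn](CCCC)(CCCC)CCCC | starting material
17 | (2Z)-2-{(2R)-1-(tert-butyldimethylsilyloxy)-3-[4-methoxy-3-(pivaloyloxy)phenyl]propan-2-yl}-3-[3-methoxy-4-(pivaloyloxy)phenyl]prop-2-en-1-ol | COc1ccc(C[C@@H](CO[Si](C)(C)C(C)(C)C)/C(CO)=C/c2ccc(OC(=O)C(C)(C)C)c(OC)c2)cc1OC(=O)C(C)(C)C | intermediate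
18 | {(2S,3R)-2-{(2S)-1-(tert-butyldimethylsilyloxy)-3-[4-methoxy-3-(pivaloyloxy)phenyl]propan-2-yl}-3-[3-methoxy-4-(pivaloyloxy)phenyl]oxiran-2-yl}methanol | COc1ccc(C[C@@H](CO[Si](C)(C)C(C)(C)C)[C@@]2(CO)O[C@@H]2c3ccc(OC(=O)C(C)(C)C)c(OC)c3)cc1OC(=O)C(C)(C)C | intermediate
19 | {(2S,3R)-2-{(2S)-1-hydroxy-3-[4-methoxy-3-(pivaloyloxy)phenyl]propan-2-yl}-3-[3-methoxy-4-(pivaloyloxy)phenyl]oxiran-2-yl}methanol | COc1ccc(C[C@@H](CO)[C@@]2(CO)O[C@@H]2c3ccc(OC(=O)C(C)(C)C)c(OC)c3)cc1OC(=O)C(C)(C)C | intermediate
20 | (2S,3S,4S)-3-(hydroxymethyl)-2-[3-methoxy-4-(pivaloyloxy)phenyl]-4-[4-methoxy-3-(pivaloyloxy)benzyl]oxolan-3-ol | COc1ccc(C[C@H]2CO[C@@H](c3ccc(OC(=O)C(C)(C)C)c(OC)c3)[C@@]2(O)CO)cc1OC(=O)C(C)(C)C | intermediate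
21 | {(2S,3S,4S)-3-hydroxy-2-[3-methoxy-4-(pivaloyloxy)phenyl]-4-[4-methoxy-3-(pivaloyloxy)benzyl]oxolan-3-yl}methyl 4-methylbenzenesulfonate | COc1ccc(C[C@H]2CO[C@@H](c3ccc(OC(=O)C(C)(C)C)c(OC)c3)[C@@]2(O)COS(=O)(=O)c4ccc(C)cc4)cc1OC(=O)C(C)(C)C | intermediate
22 | (3S,4S,7S)-4-[3-methoxy-4-(pivaloyloxy)phenyl]-7-[4-methoxy-3-(pivaloyloxy)benzyl]-1,5-dioxaspiro[2.4]heptane (formed in the flask) | COc1ccc(C[C@H]2CO[C@@H](c3ccc(OC(=O)C(C)(C)C)c(OC)c3)[C@@]23CO3)cc1OC(=O)C(C)(C)C | intermediate
23 | 5-{[(3S,4S,7S)-4-(4-hydroxy-3-methoxyphenyl)-1,5-dioxaspiro[2.4]heptan-7-yl]methyl}-2-methoxyphenol | COc1ccc(C[C@H]2CO[C@@H](c3ccc(O)c(OC)c3)[C@@]23CO3)cc1O | target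

## Step count and least certain steps

Total step count: 14. Longest linear sequence: 12 steps (from 1 through steps 1–4 and 7–14); the ring B branch (steps 5 and 6, from 9) joins at step 7.

**Step 12 (key step).** The most likely failure is ionisation of the activated oxirane at benzylic C2 before the C5 hydroxyl has bonded. That would give a planar cation and hence loss of inversion at C2, or a 1,2-shift to a carbonyl compound. The cause is residual cation stabilisation by ring B and the strained 5-endo trajectory, which slows the SN2-like path. Fallback: setting out from 17, the silyl ether would be removed first (Bu4NF, AcOH, THF) to give the ene-diol (2R)-2-[4-methoxy-3-(pivaloyloxy)benzyl]-3-[(Z)-3-methoxy-4-(pivaloyloxy)benzylidene]butane-1,4-diol F1. F1 would then be epoxidised with a full equivalent of Ti(OiPr)4 and L-(+)-diethyl tartrate and t-BuOOH at −20 → 0 °C. The oxirane would form as its titanium 2,3-epoxy alkoxide, and within this chelate the C5 oxygen should open the distal carbon C2 with inversion, without any Brønsted acid and without isolating the epoxide. This returns to the route at 20.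

**Step 8.** The most likely failure is incomplete control of enolate geometry (a mixture of alkene isomers after triflation), because the outcome rests only on the thermodynamic preference of the potassium enolate. Fallback: setting out from 13, the mixture of 15 and its isomer (1E,3S)-3-[(tert-butyldimethylsilyloxy)methyl]-1-[3-methoxy-4-(pivaloyloxy)phenyl]-4-[4-methoxy-3-(pivaloyloxy)phenyl]but-1-en-2-yl trifluoromethanesulfonate F2 would be carried through the hydroxymethylation of step 9. This would give 17 together with (2E)-2-{(2R)-1-(tert-butyldimethylsilyloxy)-3-[4-methoxy-3-(pivaloyloxy)phenyl]propan-2-yl}-3-[3-methoxy-4-(pivaloyloxy)phenyl]prop-2-en-1-ol F3. The geometry would then be corrected under thermodynamic control: catalytic PhSSPh with light (or catalytic I2) equilibrates the styrenyl double bond by reversible radical addition. The isomer with ring B cis to the small CH2OH group and trans to the branched substituent should dominate, and residual F3 would be recycled. This returns at 17.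

**Step 10.** The most likely failure is slow turnover with eroded facial selectivity, and possibly titanium-induced opening of the aryl oxirane. The cause is that the cis-aryl group and the branched C2 substituent crowd the Ti(OiPr)4–tartrate reagent. Fallback: setting out from 17, a hydroxyl-directed epoxidation with VO(acac)2 (cat.) and t-BuOOH in CH2Cl2 at 0 °C would replace reagent control by substrate direction. It would give 18 and its diastereomer {(2R,3S)-2-{(2S)-1-(tert-butyldimethylsilyloxy)-3-[4-methoxy-3-(pivaloyloxy)phenyl]propan-2-yl}-3-[3-methoxy-4-(pivaloyloxy)phenyl]oxiran-2-yl}methanol F4. Because C4 is fixed, the two are diastereomers and would be separated by chromatography. This returns at 18.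

**Step 9.** The most likely failure is slow transfer of the sp3 hydroxymethyl group from tin to the crowded alkenylpalladium, which would let reduction of the triflate or its hydrolysis back to the ketone take over. Fallback: setting out from 15, a palladium-catalysed formylation (Pd(PPh3)4, CO at 1 atm, slow addition of Bu3SnH, THF, 50 °C) would give the enal (2Z)-2-{(2R)-1-(tert-butyldimethylsilyloxy)-3-[4-methoxy-3-(pivaloyloxy)phenyl]propan-2-yl}-3-[3-methoxy-4-(pivaloyloxy)phenyl]prop-2-enal F5. Luche reduction of F5 (NaBH4, CeCl3·7H2O, MeOH, −40 °C) should reduce only the aldehyde. This returns at 17.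

**Step 14.** The most likely failure is slow methanolysis of the hindered pivalates, which would leave the oxirane and the para-phenoxide benzylic ether in basic methanol for long enough that the oxirane is opened by methanol or C2 ionises towards a quinone methide. Fallback: setting out from 21, the oxirane would be closed with a non-nucleophilic base (NaH, THF, 0 °C) and 22 isolated. The two aryl pivalates would then be cleaved reductively at low temperature (i-Bu2AlH, CH2Cl2, −78 °C, potassium sodium tartrate work-up), which avoids a basic nucleophilic medium. This returns at 23 and makes no new compound.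

## Further compounds

F1 | step 12 | (2R)-2-[4-methoxy-3-(pivaloyloxy)benzyl]-3-[(Z)-3-methoxy-4-(pivaloyloxy)benzylidene]butane-1,4-diol | COc1ccc(C[C@@H](CO)/C(CO)=C/c2ccc(OC(=O)C(C)(C)C)c(OC)c2)cc1OC(=O)C(C)(C)C
F2 | step 8 | (1E,3S)-3-[(tert-butyldimethylsilyloxy)methyl]-1-[3-methoxy-4-(pivaloyloxy)phenyl]-4-[4-methoxy-3-(pivaloyloxy)phenyl]but-1-en-2-yl trifluoromethanesulfonate | COc1ccc(C[C@@H](CO[Si](C)(C)C(C)(C)C)/C(OS(=O)(=O)C(F)(F)F)=C\c2ccc(OC(=O)C(C)(C)C)c(OC)c2)cc1OC(=O)C(C)(C)C
F3 | step 8 | (2E)-2-{(2R)-1-(tert-butyldimethylsilyloxy)-3-[4-methoxy-3-(pivaloyloxy)phenyl]propan-2-yl}-3-[3-methoxy-4-(pivaloyloxy)phenyl]prop-2-en-1-ol | COc1ccc(C[C@@H](CO[Si](C)(C)C(C)(C)C)/C(CO)=C\c2ccc(OC(=O)C(C)(C)C)c(OC)c2)cc1OC(=O)C(C)(C)C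
F4 | step 10 | {(2R,3S)-2-{(2S)-1-(tert-butyldimethylsilyloxy)-3-[4-methoxy-3-(pivaloyloxy)phenyl]propan-2-yl}-3-[3-methoxy-4-(pivaloyloxy)phenyl]oxiran-2-yl}methanol | COc1ccc(C[C@@H](CO[Si](C)(C)C(C)(C)C)[C@]2(CO)O[C@H]2c3ccc(OC(=O)C(C)(C)C)c(OC)c3)cc1OC(=O)C(C)(C)C
F5 | step 9 | (2Z)-2-{(2R)-1-(tert-butyldimethylsilyloxy)-3-[4-methoxy-3-(pivaloyloxy)phenyl]propan-2-yl}-3-[3-methoxy-4-(pivaloyloxy)phenyl]prop-2-enal | COc1ccc(C[C@@H](CO[Si](C)(C)C(C)(C)C)/C(C=O)=C/c2ccc(OC(=O)C(C)(C)C)c(OC)c2)cc1OC(=O)C(C)(C)C
F0 | step 14 | none | none
A1 | alternative 1 | diethyl (2S,4Z)-2-[3-methoxy-4-(triisopropylsilyloxy)phenyl]-4-[4-methoxy-3-(triisopropylsilyloxy)benzylidene]oxolane-3,3-dicarboxylate | CCOC(=O)C1(C(=O)OCC)[C@H](c2ccc(O[Si](C(C)C)(C(C)C)C(C)C)c(OC)c2)OC/C1=C\c3ccc(OC)c(O[Si](C(C)C)(C(C)C)C(C)C)c3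
A2 | alternative 1 | diethyl 2-[3-methoxy-4-(triisopropylsilyloxy)benzylidene]propanedioate | CCOC(=O)C(=Cc1ccc(O[Si](C(C)C)(C(C)C)C(C)C)c(OC)c1)C(=O)OCC
A3 | alternative 1 | prop-2-yn-1-ol | OCC#C
A4 | alternative 1 | (5-iodo-2-methoxyphenoxy)triisopropylsilane | COc1ccc(I)cc1O[Si](C(C)C)(C(C)C)C(C)C
A5 | alternative 2 | (2R,4R)-2-[4-(tert-butyldimethylsilyloxy)-3-methoxyphenyl]-4-[3-(tert-butyldimethylsilyloxy)-4-methoxybenzyl]-3-methylideneoxolane | COc1ccc(C[C@H]2CO[C@@H](c3ccc(O[Si](C)(C)C(C)(C)C)c(OC)c3)C2=C)cc1O[Si](C)(C)C(C)(C)C
A6 | alternative 2 | tert-butyl{2-methoxy-4-[(1R)-1-{(2E)-3-[3-(tert-butyldimethylsilyloxy)-4-methoxyphenyl]prop-2-enyloxy}prop-2-ynyl]phenoxy}dimethylsilane | C#C[C@@H](OC/C=C/c1ccc(OC)c(O[Si](C)(C)C(C)(C)C)c1)c2ccc(O[Si](C)(C)C(C)(C)C)c(OC)c2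
A7 | alternative 3 | (2S,3S,4S)-3-[(tert-butyldimethylsilyloxy)methyl]-2-[3-methoxy-4-(triisopropylsilyloxy)phenyl]-4-[4-methoxy-3-(triisopropylsilyloxy)benzyl]oxolan-3-ol | COc1ccc(C[C@H]2CO[C@@H](c3ccc(O[Si](C(C)C)(C(C)C)C(C)C)c(OC)c3)[C@@]2(O)CO[Si](C)(C)C(C)(C)C)cc1O[Si](C(C)C)(C(C)C)C(C)C
A8 | alternative 3 | {[(1S,2S,3E)-2-[(tert-butyldimethylsilyloxy)methyl]-2-hydroxy-1-[3-methoxy-4-(triisopropylsilyloxy)phenyl]-4-[4-methoxy-3-(triisopropylsilyloxy)phenyl]but-3-en-1-yl]oxy}acetic acid | OC(=O)CO[C@@H](c1ccc(O[Si](C(C)C)(C(C)C)C(C)C)c(OC)c1)[C@@](O)(CO[Si](C)(C)C(C)(C)C)/C=C/c2ccc(OC)c(O[Si](C(C)C)(C(C)C)C(C)C)c2
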